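**Assumption:** Marchantin G has no stereocentre and its macrocycle is conformationally mobile, so "single enantiomer" is taken to mean the one achiral compound; no stereocontrol is needed.

## Retrosynthetic overview

1. Ring B comes from methyl gallate (1) through its C2v-symmetric 4-O-methyl diol (2). All four benzene rings are bought; the only ring made is the 18-membered macrocycle.
2. Rings C and D are joined by SNAr of phenol 3 on fluoroaldehyde 4, giving diaryl ether 5. Ring A is added by Wittig reaction with phosphonium salt 6, giving bromostilbene 7.
3. Key disconnection: the ring A–O–ring B ether is made by Cu-catalysed mono-O-arylation of unprotected diol 2 with 7, giving 8. Both OH groups are equivalent, and the one left over is the C-5 OH of the target.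
4. Hydrogenation gives 9. The macrocycle is then closed at the ArB–C(=O)–CH–ArC bond by a macro-Dieckmann (crossed Claisen) condensation, giving 10.
5. BBr3 removes both O-methyl groups and the extra CO2Me (as CO2), giving marchantin G (11).

## Route

**Step 1**
Reactants: 1, methyl gallate (methyl 3,4,5-trihydroxybenzoate)
Product: 2, methyl 3,5-dihydroxy-4-methoxybenzoate (C2v-symmetric diol)
Conditions: MeI (1.1 equiv), Li2CO3, DMF, 45 °C
Reagents that add atoms: iodomethane, CI
Why: The 4-OH (para to the ester) is the most acidic phenol of methyl gallate, so a weak base forms only that phenoxide and Williamson O-methylation occurs there, keeping the molecule symmetric; no stereocentre.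

**Step 2**
Reactants: 3, methyl 2-(3-hydroxyphenyl)acetate; 4, 2-fluoro-3-methoxybenzaldehyde
Product: 5, methyl 2-[3-(2-formyl-6-methoxyphenoxy)phenyl]acetate
Conditions: K2CO3, DMAc, 110 °C, Ar
Reagents that add atoms: none
Why: SNAr: the fluoride ortho to the formyl group is displaced by the phenoxide through a Meisenheimer intermediate, and carbonate is too weak to enolise the arylacetate appreciably; no stereocentre.

**Step 3**
Reactants: 5; 6, (4-bromobenzyl)triphenylphosphonium bromide
Product: 7, methyl 2-[3-[2-[2-(4-bromophenyl)ethenyl]-6-methoxyphenoxy]phenyl]acetate (E/Z mixture)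
Conditions: K2CO3, 18-crown-6 (cat.), CH2Cl2, reflux
Reagents that add atoms: none
Why: Wittig olefination of the aromatic aldehyde with a semi-stabilised benzylic ylide under mild solid–liquid conditions that spare the enolisable ester; the E/Z mixture does not matter because the alkene is hydrogenated in step 5.

**Step 4 (key step)**
Reactants: 7; 2 (3 equiv, excess recovered)
Product: 8, methyl 3-hydroxy-4-methoxy-5-[4-[2-[3-methoxy-2-[3-(2-methoxy-2-oxoethyl)phenoxy]phenyl]ethenyl]phenoxy]benzoate (E/Z mixture)
Conditions: CuI (10 mol%), N,N-dimethylglycine·HCl (30 mol%), Cs2CO3, dioxane, 100 °C, Ar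
Reagents that add atoms: none
Why: Ullmann-type Cu(I)/amino-acid-catalysed diaryl ether synthesis that desymmetrises 2: the two OH groups are equivalent so there is no regiochemical issue, excess diol keeps bis-arylation minor, and the untouched OH becomes the C-5 OH of the target without any protecting group.

**Step 5**
Reactants: 8
Product: 9, methyl 3-hydroxy-4-methoxy-5-[4-[2-[3-methoxy-2-[3-(2-methoxy-2-oxoethyl)phenoxy]phenyl]ethyl]phenoxy]benzoate
Conditions: H2 (1 atm), 10% Pd/C, EtOAc–MeOH, rt
Reagents that add atoms: none (H2 adds only hydrogen)
Why: Catalytic hydrogenation of the stilbene C=C; diaryl ethers, esters and the phenol are inert, no C–halogen or benzylic C–O bond remains, and the flexible CH2CH2 tether needed for cyclisation is formed.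

**Step 6**
Reactants: 9
Product: 10, macrocyclic β-keto ester: marchantin G in which the ring-B OH para to the ketone and the ring-D OH are methyl ethers and the CH2 between the ketone and ring C carries CO2Me (racemic, largely enolised)
Conditions: NaHMDS (4 equiv), THF, 0 → 45 °C, syringe-pump addition of 9 over 12 h (final 2 mM); AcOH quench
Reagents that add atoms: none
Why: Intramolecular crossed Claisen (macro-Dieckmann) condensation: only the arylacetate can enolise and only the benzoate can accept, so regiochemistry is fixed, high dilution favours the 18-membered ring, and deprotonation of the acidic α-aryl β-keto ester drives the reaction; the new CH(CO2Me) centre is racemic and is removed in step 7.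

**Step 7**
Reactants: 10
Product: 11, marchantin G
Conditions: BBr3 (10 equiv), CH2Cl2, −78 °C → rt, 16 h; then H2O/THF, 50 °C, 1 h
Reagents that add atoms: none (water supplies only hydrogen)
Why: BBr3 Lewis-acid cleavage of both aryl methyl ethers and the aliphatic methyl ester, followed by decarboxylation of the resulting α,β-diaryl β-keto acid on warm aqueous work-up; diaryl ethers and the aryl ketone are stable to BBr3, and no stereocentre remains.

## Compound list

1 | methyl gallate (methyl 3,4,5-trihydroxybenzoate) | COC(=O)c1cc(O)c(O)c(O)c1 | starting material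
2 | methyl 3,5-dihydroxy-4-methoxybenzoate | COC(=O)c1cc(O)c(OC)c(O)c1 | intermediate
3 | methyl 2-(3-hydroxyphenyl)acetate | COC(=O)Cc1cccc(O)c1 | starting material
4 | 2-fluoro-3-methoxybenzaldehyde | COc1cccc(C=O)c1F | starting material
5 | methyl 2-[3-(2-formyl-6-methoxyphenoxy)phenyl]acetate | COC(=O)Cc1cccc(Oc2c(C=O)cccc2OC)c1 | intermediate
6 | (4-bromobenzyl)triphenylphosphonium bromide | Brc1ccc(C[P+](c2ccccc2)(c2ccccc2)c2ccccc2)cc1.[Br-] | starting material
7 | methyl 2-[3-[2-[2-(4-bromophenyl)ethenyl]-6-methoxyphenoxy]phenyl]acetate, E/Z mixture | COC(=O)Cc1cccc(Oc2c(C=Cc3ccc(Br)cc3)cccc2OC)c1 | intermediate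
8 | methyl 3-hydroxy-4-methoxy-5-[4-[2-[3-methoxy-2-[3-(2-methoxy-2-oxoethyl)phenoxy]phenyl]ethenyl]phenoxy]benzoate, E/Z mixture | COC(=O)Cc1cccc(Oc2c(C=Cc3ccc(Oc4cc(C(=O)OC)cc(O)c4OC)cc3)cccc2OC)c1 | intermediate
9 | methyl 3-hydroxy-4-methoxy-5-[4-[2-[3-methoxy-2-[3-(2-methoxy-2-oxoethyl)phenoxy]phenyl]ethyl]phenoxy]benzoate | COC(=O)Cc1cccc(Oc2c(CCc3ccc(Oc4cc(C(=O)OC)cc(O)c4OC)cc3)cccc2OC)c1 | intermediate
10 | di-O-methyl marchantin G bearing CO2Me on the carbon between the ketone and ring C (racemic at that carbon) | O=C1C(C(=O)OC)c2cccc(c2)Oc2c(OC)cccc2CCc2ccc(cc2)Oc2cc1cc(O)c2OC | intermediate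
11 | marchantin G (achiral) | O=C1Cc2cccc(c2)Oc2c(O)cccc2CCc2ccc(cc2)Oc2cc1cc(O)c2O | target

## Summary

**Total steps:** 7.
**Longest linear sequence:** 6 steps (3/4 → 5 → 7 → 8 → 9 → 10 → 11); the 1 → 2 branch joins at step 4.

**Three steps most likely to fail, with fallbacks:**

1. **Step 6 (macro-Dieckmann).** Risks are oligomerisation and a sluggish, electron-rich benzoate acceptor. Fallback: close the ring at the C–O bond instead. Reduce 7 with diimide (keeps ArBr), saponify, form the ArB–CO–CH2–ArC ketone intermolecularly by decarboxylative Claisen of the arylacetic acid enediolate with bis-silylated 2, then run the Ullmann etherification intramolecularly on the free symmetric 3,5-diol (either OH gives the same macrocycle).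
2. **Step 4 (desymmetrising mono-Ullmann on the unprotected diol).** Risks are slow coupling of a hindered, ester-bearing phenol and bis-arylation. Fallback: reverse the polarity and order. Desymmetrise 2 by SNAr on 4-fluorobenzaldehyde (no copper), convert the aldehyde to the benzylphosphonium salt (NaBH4, then PPh3·HBr), and form the A–D stilbene by Wittig reaction with aldehyde 5.
3. **Step 7 (one-pot demethylation, ester cleavage and decarboxylation).** The risk is incomplete cleavage of the β-keto ester, giving mixtures. Fallback: remove the ester in its own step by Krapcho dealkoxycarbonylation of 10 (LiCl, wet DMSO, 140 °C), then use BBr3 only for the two aryl methyl ethers.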